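**Plan**

- Retrosynthesis: the acid is taken back to its methyl ester and the two furan C–H bonds at C3'/C4' to C–Si bonds. The furan bonds C2'–C3' and C4'–C5' are then cut, giving a 2-alkyl-4-phenyloxazole and a bis-silyl alkyne. Further back, C4–C5 is cut (acetylide alkylation), then C5≡C6 (one-carbon homologation of an aldehyde), then the oxazole (primary amide plus α-bromoketone).
- Enabling feature: furan O1', C2' (carrying chain carbon C19) and C5'–H already exist as O1, C2 and C5 of the oxazole. Only C3' and C4' must be brought in, while N3 and C4–Ph leave as benzonitrile.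
- Forward order: pentadecanolide supplies oxazole C2 and C6–C19 (ammonolysis, O-acetylation, oxazole formation, oxidation, alkyne homologation). The C1–C4 unit is joined as a bromo-orthoester. The oxazole ring is then exchanged for the furan, the only ring of the target, and desilylation and saponification finish the route.
- Stereochemistry: nothing to set; the bridgehead centres of the transient cycloadduct disappear on cycloreversion.

Key step: step 7

Remark on the chemistry: the target is achiral (no stereocentre, no stereogenic double bond). Chain atoms are numbered C1 (carboxyl) to C19, furan atoms O1' and C2'–C5'.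

Step 1
Reactants: 1 pentadecanolide (oxacyclohexadecan-2-one)
Product: 2 15-hydroxypentadecanamide
Conditions: NH3 (7 M in MeOH, excess), sealed vessel, 80 °C
Reagents that add atoms: ammonia, N
Why: Ester ammonolysis: the unstrained 16-membered lactone behaves as an ordinary ester and should be opened by ammonia at the acyl carbon, the freed primary alcohol being inert.

Step 2
Reactants: 2 15-hydroxypentadecanamide
Product: 3 15-amino-15-oxopentadecyl acetate
Conditions: Ac2O (1.2 equiv), pyridine, 0 °C to rt
Reagents that add atoms: acetic anhydride, CC(=O)OC(C)=O
Why: O-Acetylation with Ac2O/pyridine is selective for the primary alcohol over the far less nucleophilic primary amide, and the acetate shields the hydroxyl from the HBr released in the next step.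

Step 3
Reactants: 3 15-amino-15-oxopentadecyl acetate; 4 2-bromoacetophenone
Product: 6 14-(4-phenyl-1,3-oxazol-2-yl)tetradecan-1-ol, via oxazole acetate 5 (not isolated)
Conditions: 4 (1.3 equiv), neat, 130 °C; then K2CO3, MeOH/THF, rt
Reagents that add atoms: 2-bromoacetophenone (4), O=C(CBr)c1ccccc1
Why: Blümlein–Lewy (Hantzsch-type) oxazole synthesis, in which the amide oxygen displaces bromide, the nitrogen closes onto the ketone and dehydration places the phenyl at C4 with C5 left as C–H, followed by carbonate-mediated methanolysis that should converge intact and partly deacetylated material on alcohol 6.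

Step 4
Reactants: 6 14-(4-phenyl-1,3-oxazol-2-yl)tetradecan-1-ol
Product: 7 14-(4-phenyl-1,3-oxazol-2-yl)tetradecanal
Conditions: Dess–Martin periodinane, CH2Cl2, 0 °C to rt
Reagents that add atoms: none
Why: Dess–Martin oxidation should stop at the aldehyde and leave the weakly basic oxazole untouched.

Step 5
Reactants: 7 14-(4-phenyl-1,3-oxazol-2-yl)tetradecanal
Product: 8 2-(pentadec-14-yn-1-yl)-4-phenyl-1,3-oxazole
Conditions: dimethyl (1-diazo-2-oxopropyl)phosphonate, K2CO3, MeOH/THF, 0 °C to rt
Reagents that add atoms: dimethyl (1-diazo-2-oxopropyl)phosphonate, COP(=O)(OC)C(=[N+]=[N-])C(C)=O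
Why: Ohira–Bestmann (Seyferth–Gilbert) homologation should convert the enolisable aldehyde into the terminal alkyne under mild carbonate conditions, adding the carbon that becomes C5.

Step 6
Reactants: 8 2-(pentadec-14-yn-1-yl)-4-phenyl-1,3-oxazole; 9 trimethyl 4-bromoorthobutyrate (4-bromo-1,1,1-trimethoxybutane)
Product: 12 methyl 19-(4-phenyl-1,3-oxazol-2-yl)nonadec-5-ynoate, via lithium acetylide 10 (not isolated), via trimethyl orthoester 11 (not isolated)
Conditions: n-BuLi (1.0 equiv), THF, −78 °C; 9, HMPA, −78 °C to rt; then 0.5 M aq. HCl, THF, 0 °C
Reagents that add atoms: trimethyl 4-bromoorthobutyrate (9), COC(CCCBr)(OC)OC; water, O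
Why: Acetylide alkylation, in which the terminal alkyne as the most acidic C–H should be deprotonated by one equivalent of n-BuLi ahead of the oxazole C5–H, the lithium acetylide displaces the primary bromide (SN2) in THF/HMPA while the orthoester masks the carboxyl carbon, and dilute acid on work-up converts the orthoester into the methyl ester.

Step 7
Reactants: 12 methyl 19-(4-phenyl-1,3-oxazol-2-yl)nonadec-5-ynoate; 13 bis(trimethylsilyl)acetylene
Product: 15 methyl 19-[3,4-bis(trimethylsilyl)furan-2-yl]nonadec-5-ynoate, via bicyclic cycloadduct 14 (not isolated)
Conditions: 13 (neat, large excess; 12 at about 0.1 M), Et3N (cat.), sealed tube, 250 °C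
Reagents that add atoms: bis(trimethylsilyl)acetylene (13), C[Si](C)(C)C#C[Si](C)(C)C
Why: The oxazole should act as a 2-azadiene (C2=N3–C4=C5, O1 becoming the bridge) in a thermal [4+2] cycloaddition with the silylalkyne across C2 and C5 to give the 7-oxa-2-azabicyclo[2.2.1]heptadiene 14, which at the same temperature undergoes retro-[4+2] loss of benzonitrile (N3 and C4 with its phenyl). The closest known reaction is the Diels–Alder/retro-Diels–Alder reaction of 4-phenyloxazole with silylated alkynes to give 3,4-bis(silyl)furans, the 2-alkyl chain here being a spectator at one bonding terminus. The furan ring is closed by intermolecular cycloaddition that forms C2'–C3' and C4'–C5' in one event, and the aromatic five-membered ring appears on cycloreversion, whose direction is set by furan aromaticity and by the conjugated nitrile that the C4 phenyl provides. No stereocentre is created in the product, since both bridgehead centres of 14 are lost again. The step needs chemoselectivity for the reagent alkyne over the substrate's own C5≡C6 bond; this is secured by running dilute in neat 13 and by the thirteen-methylene tether, which makes intramolecular addition entropically negligible. The symmetric dienophile leaves no regiochemical question, and Et3N keeps the melt free of acid that could cleave C–Si bonds.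

Step 8
Reactants: 15 methyl 19-[3,4-bis(trimethylsilyl)furan-2-yl]nonadec-5-ynoate
Product: 17 methyl 19-(furan-2-yl)nonadec-5-ynoate, via monosilyl furan 16 (not isolated)
Conditions: CF3CO2H (excess), CH2Cl2, 0 °C to rt
Reagents that add atoms: none
Why: Acid-mediated ipso-protodesilylation (electrophilic aromatic substitution), in which protonation at each silicon-bearing β-carbon gives a cation stabilised by the ring oxygen and the β-silicon effect before the silyl group leaves as its trifluoroacetate, the crowded C3' silyl next to the chain being expected to go first.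

Step 9
Reactants: 17 methyl 19-(furan-2-yl)nonadec-5-ynoate
Product: 19 19-(furan-2-yl)nonadec-5-ynoic acid, via lithium carboxylate 18 (not isolated)
Conditions: LiOH·H2O, THF/MeOH/H2O, rt; then 1 M aq. HCl to pH 4, 0 °C
Reagents that add atoms: lithium hydroxide, [Li+].[OH-]
Why: Ester saponification by hydroxide (acyl substitution) is compatible with the furan and the isolated alkyne, and cold acidification only to about pH 4 should free the acid without exposing the 2-alkylfuran to strong acid.

**Compound list**

1 | pentadecanolide (oxacyclohexadecan-2-one) | O=C1CCCCCCCCCCCCCCO1 | starting material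
2 | 15-hydroxypentadecanamide | NC(=O)CCCCCCCCCCCCCCO | intermediate
3 | 15-amino-15-oxopentadecyl acetate | CC(=O)OCCCCCCCCCCCCCCC(N)=O | intermediate
4 | 2-bromoacetophenone | O=C(CBr)c1ccccc1 | starting material
5 | 14-(4-phenyl-1,3-oxazol-2-yl)tetradecyl acetate (formed in the flask, not isolated) | CC(=O)OCCCCCCCCCCCCCCc1nc(-c2ccccc2)co1 | intermediate
6 | 14-(4-phenyl-1,3-oxazol-2-yl)tetradecan-1-ol | OCCCCCCCCCCCCCCc1nc(-c2ccccc2)co1 | intermediate
7 | 14-(4-phenyl-1,3-oxazol-2-yl)tetradecanal | O=CCCCCCCCCCCCCCc1nc(-c2ccccc2)co1 | intermediate
8 | 2-(pentadec-14-yn-1-yl)-4-phenyl-1,3-oxazole | C#CCCCCCCCCCCCCCc1nc(-c2ccccc2)co1 | intermediate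
9 | trimethyl 4-bromoorthobutyrate (4-bromo-1,1,1-trimethoxybutane) | COC(CCCBr)(OC)OC | starting material
10 | lithium acetylide of 8, [15-(4-phenyl-1,3-oxazol-2-yl)pentadec-1-yn-1-yl]lithium (formed in the flask, not isolated) | [Li]C#CCCCCCCCCCCCCCc1nc(-c2ccccc2)co1 | intermediate
11 | 2-(19,19,19-trimethoxynonadec-14-yn-1-yl)-4-phenyl-1,3-oxazole (formed in the flask, not isolated) | COC(OC)(OC)CCCC#CCCCCCCCCCCCCCc1nc(-c2ccccc2)co1 | intermediate
12 | methyl 19-(4-phenyl-1,3-oxazol-2-yl)nonadec-5-ynoate | COC(=O)CCCC#CCCCCCCCCCCCCCc1nc(-c2ccccc2)co1 | intermediate
13 | bis(trimethylsilyl)acetylene | C[Si](C)(C)C#C[Si](C)(C)C | starting material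
14 | methyl 19-[3-phenyl-5,6-bis(trimethylsilyl)-7-oxa-2-azabicyclo[2.2.1]hepta-2,5-dien-1-yl]nonadec-5-ynoate (racemic, transient, not isolated) | COC(=O)CCCC#CCCCCCCCCCCCCCC12OC(C(=N1)c1ccccc1)C(=C2[Si](C)(C)C)[Si](C)(C)C | intermediate
15 | methyl 19-[3,4-bis(trimethylsilyl)furan-2-yl]nonadec-5-ynoate | COC(=O)CCCC#CCCCCCCCCCCCCCc1occ([Si](C)(C)C)c1[Si](C)(C)C | intermediate
16 | methyl 19-[4-(trimethylsilyl)furan-2-yl]nonadec-5-ynoate (expected mono-desilylation stage, not isolated) | COC(=O)CCCC#CCCCCCCCCCCCCCc1cc([Si](C)(C)C)co1 | intermediate
17 | methyl 19-(furan-2-yl)nonadec-5-ynoate | COC(=O)CCCC#CCCCCCCCCCCCCCc1ccco1 | intermediate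
18 | lithium 19-(furan-2-yl)nonadec-5-ynoate (formed in the flask, not isolated) | [Li+].[O-]C(=O)CCCC#CCCCCCCCCCCCCCc1ccco1 | intermediate
19 | 19-(furan-2-yl)nonadec-5-ynoic acid | O=C(O)CCCC#CCCCCCCCCCCCCCc1ccco1 | target

**Step count and risks**

Total step count: 9. Longest linear sequence: 9 steps (1 to 19); compounds 4, 9 and 13 are purchased.

Steps most likely to fail:

1. Step 7. The 2-alkyl terminus and the two trimethylsilyl groups crowd both forming bonds, so the cycloaddition may be slow enough that prolonged heating at 250 °C degrades the chain before conversion is complete. Fallback: setting out from 12, the oxazole would be heated in a sealed tube with ethynyltrimethylsilane and catalytic Et3N, a smaller monosilyl dienophile. The same cycloaddition and loss of benzonitrile should then give methyl 19-[3-(trimethylsilyl)furan-2-yl]nonadec-5-ynoate F1 together with its 4-silyl regioisomer 16. The mixture needs no separation, because CF3CO2H in CH2Cl2 should protodesilylate both isomers to 17, where the route is rejoined.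

2. Step 8. After the first, sterically accelerated loss of silicon, the second ipso-protonation must compete with protonation at the free C5' position. The reaction may therefore stall at the monosilyl stage, or the electron-rich 2-alkylfuran may oligomerise under prolonged acid exposure. Fallback: setting out from 15, the ester would be saponified first (LiOH·H2O, THF/MeOH/H2O) to 19-[3,4-bis(trimethylsilyl)furan-2-yl]nonadec-5-ynoic acid F2. Both C–Si bonds would then be cleaved by nucleophilic attack at silicon with tetrabutylammonium fluoride in wet DMSO at about 80 °C (fluoride-induced protodesilylation of heteroaryl silanes), the carboxylate being inert. Acidification to pH 4 returns the route directly at the target 19.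

3. Step 6. n-BuLi may partly metalate the oxazole (C5–H or the CH2 next to C2), the SN2 displacement may be slow, or the orthoester may be lost early so that the acetylide attacks the resulting ester. Fallback: setting out from 8, the strong base is avoided by a Sonogashira coupling of an unactivated primary alkyl bromide. Alkyne 8 and methyl 4-bromobutanoate would be coupled with [Pd(η3-C3H5)Cl]2 (cat.), 1,3-bis(1-adamantyl)imidazolium chloride (cat.), CuI (cat.) and Cs2CO3 in DMF/Et2O at 45 °C. This gives the methyl ester 12 directly, where the route is rejoined.

Further compounds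
F1 | step 7 | methyl 19-[3-(trimethylsilyl)furan-2-yl]nonadec-5-ynoate | COC(=O)CCCC#CCCCCCCCCCCCCCc1occc1[Si](C)(C)C
F2 | step 8 | 19-[3,4-bis(trimethylsilyl)furan-2-yl]nonadec-5-ynoic acid | O=C(O)CCCC#CCCCCCCCCCCCCCc1occ([Si](C)(C)C)c1[Si](C)(C)C
F0 | step 6 | none | none
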